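## The problem

Target 22 is a (3R)-isoflavanone: a 5,7-dihydroxy-6-methylchroman-4-one (ring A fused to the dihydropyranone ring C) bearing at C3 a 2′,4′-dihydroxyphenyl ring B with an (E)-geranyl chain at C5′. Three unions are needed: ring A to ring C through O1–C8a and C4–C4a, ring B to C3, and the C10 chain to C5′. Because the ring A methyl lies between two hydroxyls, any phloroglucinol-based route must also decide between the 6-methyl and the 8-methyl chromanone. C3 is the only stereocentre, so no other centre can relay its configuration and it has to come from a reagent or catalyst. As a benzylic CH next to the C4 ketone, C3 is lost through the enol whenever acid or base reaches it at the ketone oxidation level. The fragile groups are four phenols on electron-rich rings and two trisubstituted alkenes, one of them close to the C4′ hydroxyl, where acid closes a chroman. Boranes, carbenes and hydrogenation attack these alkenes, which excludes benzyl ethers and fixes the order of events. The enabling feature is that O1 belongs to a phenol whose ortho carbons C4a and C8 are interchanged by the axis through C8a and C6–CH3, and whose para carbon C6 is methylated. An annulation that joins C4 to an ortho carbon and C2 to O1 can therefore give only one constitution, and it leaves a C3=C4 alkene at which C3–H and C4–O can be added under reagent control while C4 stays a carbinol.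

## Retrosynthesis

**22 ⇒ 21.** The four aryl O–CH2OCH3 bonds are cut last. Acetal ethers are chosen over benzyl ethers (hydrogenolysis would reduce the geranyl chain) and over silyl ethers (an ortho-lithiated aryl silyl ether rearranges). The forward step must remove four acetals with dilute acid without enolising C3 or protonating the chain.

**21 ⇒ 20.** The C4 carbonyl is taken back to the carbinol. Compared with carrying the ketone through the organometallic step, this keeps C3 non-enolisable while strong base is present. The forward step needs a neutral oxidant that ignores trisubstituted alkenes.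

**20 ⇒ 17 + 18.** The C5′–CH2 bond to the geranyl chain is cut, leaving a bromine on ring B. Attaching the chain earlier would expose its alkenes to the borane of the preceding step. Attaching it later, at the ketone level, would forbid an aryllithium. The forward step asks for bromine–lithium exchange in the presence of a lithium alkoxide (19) and allylic substitution at the unsubstituted terminus of 18 with the E alkene retained.

**17 ⇒ 15.** The C3–H and C4–O bonds are removed together, revealing the C3=C4 alkene of an isoflav-3-ene. The neighbouring options, conjugate reduction of an isoflavone or arylation of a chromanone, create C3 beside a ketone and so at its most labile. Here C3 is created beside a carbinol. The forward step needs boron at C4, syn addition and reagent control of the alkene face (organoborane 16).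

**15 ⇒ 4 + 12.** C4–C4a and O1–C2 are cut in one operation, through ortho-quinone methide 14 and benzodioxaborin 13. This divides the molecule into its two aromatic halves and makes ring C in the same step, where a deoxybenzoin route would need separate acylation, one-carbon insertion and ring closure. The precursors are a symmetric phenol and a 2-arylacrolein, each a few steps from a commercial resorcinol. The forward reaction must attack the aldehyde carbon with the ortho carbon of 4, not the β-carbon and not through oxygen, and must outrun self-condensation of 12.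

**12 ⇒ 11 ⇒ 9 ⇒ 6 + 7 ⇒ 5.** The α-methylene C=C of 12 is cut to arylacetaldehyde 11 and a one-carbon unit. The aldehyde is traced to the terminal alkene of allylarene 9 (through diol 10). The aryl–allyl bond is traced to aryllithium 8, made by exchanging one of the two equivalent bromines of 6, the bis-acetal of 5. The second bromine is the later geranyl site, so the symmetry of 5 settles the 1′,2′,4′,5′ pattern of ring B.

**4 ⇒ 2 ⇒ 1.** The C8a–O bond of phenol 4 is cut to a C–H bond of 2 (through boronate 3). That position is the only one on 2 without an ortho neighbour, so a sterically governed borylation finds it. This replaces a selective protection of 2-methylphloroglucinol, which would have to distinguish three hydroxyls.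

## Roads not taken

**Alternative 1:** The cut is O1–C8a and C4a–C5, so that rings C and A both come from one open chain, the hydroxy trioxo ester A1, which already carries ring B and its geranyl chain. In the forward direction PPTS would close the C2 hydroxyl onto the C8a ketone to a dihydropyranone. Mg(OMe)2 would then drive Claisen attack of C4a on the C5 ester and aromatisation to A2, racemic 22 with ring B as its bis(methoxymethyl) ether.
- Merits: the ring A hydroxyls arise unprotected, the 6-methyl position is fixed by the chain, and only one deprotection follows the key step against four steps in the chosen plan. On step count after the key step this road is better.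
- Weak points: C3 lies between a ketone and an aryl group throughout and meets a basic magnesium alkoxide, so A2 can only be racemic and a resolution would be unavoidable. A1 is a poly-β-carbonyl compound whose β-hydroxy ketone can dehydrate or fragment by retro-aldol reaction. Aldol and Claisen modes of ring A closure compete. Assembling A1 would take more steps than 4 and 12 together.
- Comparison: against the shorter endgame the chosen plan sets reagent control of C3 and two fragments that are each made in a few standard steps.

**Alternative 2:** The cut is C2–C3. The α-aryl α-diazo ketone A3 would lose nitrogen on Rh2(S-PTTL)4 or its enantiomer, and the C3 carbene would insert into a C–H bond of the C8a methoxy group to give A4, the tetrakis(tert-butyldimethylsilyl) ether of 22.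
- Merits: C3 is set catalytically, at the final oxidation level, in the ring-closing event. Only one step follows. Silyl ethers come off with buffered fluoride, which is gentler on the geranyl chain than acid. On these points this road is as good as or better than the chosen one.
- Weak points: insertion into a methyl C–H bond through a six-membered transition state has to compete with oxonium ylide formation at the methoxy oxygen and 1,2-shift, with attack on two electron-rich rings, with cyclopropanation of the geranyl alkenes (which must already be present) and with Wolff rearrangement. The level and sense of asymmetric induction for this insertion are unknown. Ring A needs one methyl and two silyl ethers on three oxygens, which brings back the regiochemical question that the symmetric phenol 4 avoids. A4 still has to be deprotected with C3 enolisable.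
- Comparison: the chosen plan is longer after the key step, but its stereo-defining step acts on an alkene with no competing reactive site, follows a known facial model, and precedes the arrival of the geranyl alkenes.

**Alternative 3:** The cut is O1–C8a. The bromo diol A5 would cyclise under CuI, 1,10-phenanthroline and Cs2CO3, the primary C2 hydroxyl displacing the C8a bromide, to give A6, which is identical with 20.
- Merits: C3 and C4 can be set in the open chain by auxiliary-controlled aldol chemistry, the most dependable stereocontrol of the four plans and surer than the hydroboration of the chosen plan. C4 stays a carbinol, the geranyl chain can be carried from the start, and A6 enters the same two-step endgame.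
- Weak points: the aryl bromide sits on a very electron-rich ring next to a branched benzylic carbinol, which is a poor case for copper-catalysed etherification at high temperature. Auxiliary attachment, aldol reaction with a hindered 2-bromobenzaldehyde, reductive auxiliary removal and cyclisation give a clearly longer linear sequence, with a stoichiometric auxiliary.
- Comparison: against the surer stereocontrol the chosen plan sets brevity and convergence, since ring C and the union of rings A and B arise in one step.

Key step: step 7

Assumption: the facial sense of monoisopinocampheylborane on 15 is taken from 1-arylcycloalkenes, which points to the reagent from (−)-α-pinene for (3R); if the sense proved opposite, the reagent from (+)-α-pinene would be used.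

## Route

Step 1
Reactants: 1 2-methylresorcinol (2-methylbenzene-1,3-diol)
Product: 2 1,3-bis(methoxymethoxy)-2-methylbenzene
Conditions: NaH (2.4 equiv), MOMCl (2.4 equiv), DMF, 0 °C → rt
Reagents that add atoms: chloromethyl methyl ether, COCCl
Why: Williamson-type O-alkylation of the bis-phenoxide; the acetal ethers tolerate the iridium catalyst, alkaline peroxide, organolithium and borane reagents used later.

Step 2
Reactants: 2 1,3-bis(methoxymethoxy)-2-methylbenzene
Product: 4 3,5-bis(methoxymethoxy)-4-methylphenol, via aryl pinacol boronate 3 (not isolated)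
Conditions: [Ir(OMe)(cod)]2 (1.5 mol%), 4,4′-di-tert-butyl-2,2′-bipyridine (3 mol%), B2pin2 (0.6 equiv), THF, 80 °C; then aq. NaOH, 30% H2O2, 0 °C → rt
Reagents that add atoms: hydrogen peroxide, OO
Why: Sterically governed iridium-catalysed C–H borylation takes the only ring hydrogen of 2 without an ortho substituent (para to the methyl group), and oxidation of the C–B bond at the same carbon gives the phenol in one pot.

Step 3
Reactants: 5 4,6-dibromoresorcinol (4,6-dibromobenzene-1,3-diol)
Product: 6 1,5-dibromo-2,4-bis(methoxymethoxy)benzene
Conditions: NaH (2.4 equiv), MOMCl (2.4 equiv), DMF, 0 °C → rt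
Reagents that add atoms: chloromethyl methyl ether, COCCl
Why: Williamson-type O-alkylation; the acetal oxygens later stabilise the ortho aryllithium species by chelation.

Step 4
Reactants: 6 1,5-dibromo-2,4-bis(methoxymethoxy)benzene; 7 allyl bromide
Product: 9 1-bromo-2,4-bis(methoxymethoxy)-5-(prop-2-en-1-yl)benzene, via aryllithium 8 (not isolated)
Conditions: n-BuLi (1.05 equiv), THF, −78 °C; then CuBr·SMe2 (10 mol%), 7 (1.5 equiv), −78 °C → rt
Reagents that add atoms: none
Why: Bromine–lithium exchange is faster than ring deprotonation and stops after one of the two equivalent bromines, because the electron-rich aryllithium resists a second exchange; copper-assisted allylation gives the same product from either allylic terminus.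

Step 5
Reactants: 9 1-bromo-2,4-bis(methoxymethoxy)-5-(prop-2-en-1-yl)benzene
Product: 11 2-[5-bromo-2,4-bis(methoxymethoxy)phenyl]acetaldehyde, via 1,2-diol 10 (not isolated)
Conditions: K2OsO4·2H2O (2 mol%), NaIO4 (4 equiv), 2,6-lutidine (2 equiv), 1,4-dioxane/H2O (3:1), rt
Reagents that add atoms: sodium periodate, [Na+].[O-]I(=O)(=O)=O (terminal source of the carbonyl oxygen, passed on through the osmium catalyst)
Why: Lemieux–Johnson oxidation: catalytic dihydroxylation of the monosubstituted alkene and periodate cleavage of the diol, with 2,6-lutidine to suppress over-oxidation; the aryl bromide and acetals are inert.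

Step 6
Reactants: 11 2-[5-bromo-2,4-bis(methoxymethoxy)phenyl]acetaldehyde
Product: 12 2-[5-bromo-2,4-bis(methoxymethoxy)phenyl]prop-2-enal
Conditions: 37% aq. CH2O (1.2 equiv), pyrrolidine (10 mol%), EtCO2H (10 mol%), i-PrOH, 45 °C; rapid silica filtration, used at once
Reagents that add atoms: formaldehyde, C=O
Why: Amine-catalysed Mannich condensation–elimination (organocatalytic α-methylenation of an aldehyde): the enamine of 11 adds to the iminium ion of formaldehyde and the amine is expelled to leave the 2-arylacrolein; the weak acid leaves the acetals intact.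

Step 7
Reactants: 4 3,5-bis(methoxymethoxy)-4-methylphenol; 12 2-[5-bromo-2,4-bis(methoxymethoxy)phenyl]prop-2-enal
Product: 15 3-[5-bromo-2,4-bis(methoxymethoxy)phenyl]-5,7-bis(methoxymethoxy)-6-methyl-2H-chromene, via 4H-1,3,2-benzodioxaborin 13 (not isolated), via vinyl ortho-quinone methide 14 (not isolated)
Conditions: PhB(OH)2 (1.0 equiv), EtCO2H (0.3 equiv), toluene, reflux, Dean–Stark; 12 added over 4 h
Reagents that add atoms: none
Why: Proposed new method: the closest known reaction type is the phenylboronic acid-templated condensation of phenols with α,β-unsaturated aldehydes to 2H-chromenes, which has been run with β-substituted enals but not with a 2-arylacrolein, so the enal class is new. Phenol 4 and PhB(OH)2 should form a mixed aryl boronate that binds the aldehyde oxygen of 12 and delivers the carbonyl carbon to the ortho carbon C4a through a six-membered array, making C4–C4a and giving benzodioxaborin 13. On heating, 13 should fragment by a retro-[4+2] process with loss of PhBO (collected as triphenylboroxine) to the vinyl ortho-quinone methide 14, in which the C5 acetal group pushes the 1-arylvinyl chain to the carbonyl side, the geometry needed for closure. Ring C then closes by thermal disrotatory oxa-6π electrocyclisation, forming O1–C2 at the unhindered terminal CH2 as a six-membered 2H-pyran and restoring the aromaticity of ring A; no stereocentre is created. The selectivity needed is ortho C-attack at the carbonyl carbon in preference to O-alkylation or conjugate addition at the β-CH2, and the boron tether secures it because only the carbonyl carbon can reach C4a while the aldehyde oxygen is held on boron. Regiochemistry needs no control, since the two ortho carbons of 4 are equivalent and the para carbon C6 carries the methyl group. The tendency of 12 to dimerise is met by adding it slowly to the preformed boronate under water removal.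

Step 8
Reactants: 15 3-[5-bromo-2,4-bis(methoxymethoxy)phenyl]-5,7-bis(methoxymethoxy)-6-methyl-2H-chromene
Product: 17 (3R,4S)-3-[5-bromo-2,4-bis(methoxymethoxy)phenyl]-5,7-bis(methoxymethoxy)-6-methyl-3,4-dihydro-2H-chromen-4-ol, via C4 isopinocampheylborane 16 (not isolated)
Conditions: IpcBH2 from (1S)-(−)-α-pinene (1.3 equiv), THF, −25 → 0 °C; then aq. NaOH, 30% H2O2, 0 °C → rt
Reagents that add atoms: hydrogen peroxide, OO
Why: Asymmetric hydroboration–oxidation of a trisubstituted aryl alkene: boron takes the less substituted C4 and hydrogen goes to C3 in a syn addition, and oxidation with retention gives the trans alcohol. The isopinocampheyl group differentiates the two faces of C3=C4; by analogy with 1-arylcycloalkenes the (−)-α-pinene series is expected to set C3 as R and C4 as S.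

Step 9
Reactants: 17 (3R,4S)-3-[5-bromo-2,4-bis(methoxymethoxy)phenyl]-5,7-bis(methoxymethoxy)-6-methyl-3,4-dihydro-2H-chromen-4-ol; 18 geranyl bromide
Product: 20 (3R,4S)-3-{5-[(2E)-3,7-dimethylocta-2,6-dien-1-yl]-2,4-bis(methoxymethoxy)phenyl}-5,7-bis(methoxymethoxy)-6-methyl-3,4-dihydro-2H-chromen-4-ol, via C5′-lithio lithium alkoxide 19 (not isolated)
Conditions: n-BuLi (2.2 equiv), THF, −78 °C; CuBr·SMe2 (1.1 equiv), −78 → −40 °C; 18 (1.3 equiv), −40 → 0 °C; then H2O
Reagents that add atoms: none
Why: The first equivalent of base forms the C4 alkoxide and the second exchanges the bromine next to the C4′ acetal; the arylcopper species derived from 19 displaces the primary allylic bromide at its unsubstituted terminus with retention of the E alkene (copper-mediated aryl–allyl coupling). C3 is not acidic at the carbinol level, so its configuration is untouched.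

Step 10
Reactants: 20 (3R,4S)-3-{5-[(2E)-3,7-dimethylocta-2,6-dien-1-yl]-2,4-bis(methoxymethoxy)phenyl}-5,7-bis(methoxymethoxy)-6-methyl-3,4-dihydro-2H-chromen-4-ol
Product: 21 (3R)-3-{5-[(2E)-3,7-dimethylocta-2,6-dien-1-yl]-2,4-bis(methoxymethoxy)phenyl}-5,7-bis(methoxymethoxy)-6-methyl-2,3-dihydro-4H-chromen-4-one
Conditions: Dess–Martin periodinane (1.5 equiv), NaHCO3, CH2Cl2, 0 °C → rt
Reagents that add atoms: none
Why: Dess–Martin oxidation of the benzylic alcohol under buffered, non-enolising conditions leaves the trisubstituted alkenes and acetals alone and should not epimerise C3.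

Step 11
Reactants: 21 (3R)-3-{5-[(2E)-3,7-dimethylocta-2,6-dien-1-yl]-2,4-bis(methoxymethoxy)phenyl}-5,7-bis(methoxymethoxy)-6-methyl-2,3-dihydro-4H-chromen-4-one
Product: 22 (3R)-3-{5-[(2E)-3,7-dimethylocta-2,6-dien-1-yl]-2,4-dihydroxyphenyl}-5,7-dihydroxy-6-methyl-2,3-dihydro-4H-chromen-4-one
Conditions: HCl (1.25 M in MeOH), THF, 0 °C → rt
Reagents that add atoms: none
Why: Acid-catalysed transacetalisation of the four aryl methoxymethyl ethers to methanol (acetal cleavage); dilute acid at or below room temperature in a large excess of methanol is chosen so that acetal exchange outruns enolisation at C3 and protonation of the geranyl alkenes, and so that the released methoxymethyl cation is trapped by solvent.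

## Compound list

1 | 2-methylresorcinol (2-methylbenzene-1,3-diol) | Cc1c(O)cccc1O | starting material
2 | 1,3-bis(methoxymethoxy)-2-methylbenzene | Cc1c(OCOC)cccc1OCOC | intermediate
3 | 2-[3,5-bis(methoxymethoxy)-4-methylphenyl]-4,4,5,5-tetramethyl-1,3,2-dioxaborolane | Cc1c(OCOC)cc(B2OC(C)(C)C(C)(C)O2)cc1OCOC | intermediate
4 | 3,5-bis(methoxymethoxy)-4-methylphenol | Cc1c(OCOC)cc(O)cc1OCOC | intermediate
5 | 4,6-dibromoresorcinol (4,6-dibromobenzene-1,3-diol) | Oc1cc(O)c(Br)cc1Br | starting material
6 | 1,5-dibromo-2,4-bis(methoxymethoxy)benzene | COCOc1cc(OCOC)c(Br)cc1Br | intermediate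
7 | allyl bromide (3-bromoprop-1-ene) | C=CCBr | starting material
8 | [5-bromo-2,4-bis(methoxymethoxy)phenyl]lithium | [Li]c1cc(Br)c(OCOC)cc1OCOC | intermediate
9 | 1-bromo-2,4-bis(methoxymethoxy)-5-(prop-2-en-1-yl)benzene | C=CCc1cc(Br)c(OCOC)cc1OCOC | intermediate
10 | 3-[5-bromo-2,4-bis(methoxymethoxy)phenyl]propane-1,2-diol (racemic) | OCC(O)Cc1cc(Br)c(OCOC)cc1OCOC | intermediate
11 | 2-[5-bromo-2,4-bis(methoxymethoxy)phenyl]acetaldehyde | O=CCc1cc(Br)c(OCOC)cc1OCOC | intermediate
12 | 2-[5-bromo-2,4-bis(methoxymethoxy)phenyl]prop-2-enal | C=C(C=O)c1cc(Br)c(OCOC)cc1OCOC | intermediate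
13 | 4-{1-[5-bromo-2,4-bis(methoxymethoxy)phenyl]ethenyl}-5,7-bis(methoxymethoxy)-6-methyl-2-phenyl-4H-1,3,2-benzodioxaborinine (racemic at C4) | C=C(c1cc(Br)c(OCOC)cc1OCOC)C1OB(c2ccccc2)Oc2cc(OCOC)c(C)c(OCOC)c21 | intermediate
14 | (6Z)-6-{2-[5-bromo-2,4-bis(methoxymethoxy)phenyl]prop-2-en-1-ylidene}-3,5-bis(methoxymethoxy)-4-methylcyclohexa-2,4-dien-1-one (vinyl chain on the carbonyl side) | O=C1C=C(OCOC)C(C)=C(OCOC)/C1=C/C(=C)c1cc(Br)c(OCOC)cc1OCOC | intermediate
15 | 3-[5-bromo-2,4-bis(methoxymethoxy)phenyl]-5,7-bis(methoxymethoxy)-6-methyl-2H-chromene | COCOc1cc(OCOC)c(Br)cc1C1=Cc2c(OCOC)c(C)c(OCOC)cc2OC1 | intermediate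
16 | chroman-4-yl(isopinocampheyl)borane: 17 with the C4 hydroxyl replaced, in the same spatial position, by BH bearing the isopinocampheyl group from (−)-α-pinene | COCOc1cc(OCOC)c(Br)cc1[C@@H]1COc2cc(OCOC)c(C)c(OCOC)c2[C@H]1[BH][C@H]1C[C@H]2C[C@@H]([C@@H]1C)C2(C)C | intermediate
17 | (3R,4S)-3-[5-bromo-2,4-bis(methoxymethoxy)phenyl]-5,7-bis(methoxymethoxy)-6-methyl-3,4-dihydro-2H-chromen-4-ol (trans) | COCOc1cc(OCOC)c(Br)cc1[C@@H]1COc2cc(OCOC)c(C)c(OCOC)c2[C@H]1O | intermediate
18 | geranyl bromide ((2E)-1-bromo-3,7-dimethylocta-2,6-diene) | CC(C)=CCC/C(C)=C/CBr | starting material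
19 | lithium (3R,4S)-3-[5-lithio-2,4-bis(methoxymethoxy)phenyl]-5,7-bis(methoxymethoxy)-6-methyl-3,4-dihydro-2H-chromen-4-olate | [Li]c1cc([C@@H]2COc3cc(OCOC)c(C)c(OCOC)c3[C@H]2O[Li])c(OCOC)cc1OCOC | intermediate
20 | (3R,4S)-3-{5-[(2E)-3,7-dimethylocta-2,6-dien-1-yl]-2,4-bis(methoxymethoxy)phenyl}-5,7-bis(methoxymethoxy)-6-methyl-3,4-dihydro-2H-chromen-4-ol (trans) | CC(C)=CCC/C(C)=C/Cc1cc([C@@H]2COc3cc(OCOC)c(C)c(OCOC)c3[C@H]2O)c(OCOC)cc1OCOC | intermediate
21 | (3R)-3-{5-[(2E)-3,7-dimethylocta-2,6-dien-1-yl]-2,4-bis(methoxymethoxy)phenyl}-5,7-bis(methoxymethoxy)-6-methyl-2,3-dihydro-4H-chromen-4-one | CC(C)=CCC/C(C)=C/Cc1cc([C@@H]2COc3cc(OCOC)c(C)c(OCOC)c3C2=O)c(OCOC)cc1OCOC | intermediate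
22 | (3R)-3-{5-[(2E)-3,7-dimethylocta-2,6-dien-1-yl]-2,4-dihydroxyphenyl}-5,7-dihydroxy-6-methyl-2,3-dihydro-4H-chromen-4-one | CC(C)=CCC/C(C)=C/Cc1cc([C@@H]2COc3cc(O)c(C)c(O)c3C2=O)c(O)cc1O | target

## Step count and risks

Total steps: 11. Longest linear sequence: 9 (steps 3 to 11, from 5).

**Step 7 (key step).** The likeliest failure is that self-condensation of the 2-arylacrolein (hetero-Diels–Alder dimerisation, polymerisation) or conjugate addition of the phenol at the β-carbon outpaces the boron-templated attack at the carbonyl carbon. Partial loss of acetal groups in hot carboxylic acid is a second concern. The fallback uses known chemistry, sets out from 4 and 12 and returns at 15, making O1–C2 first and closing the ring at C3=C4.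
- Ortho-formylation of 4 (MgCl2, Et3N, paraformaldehyde, MeCN, reflux) gives 6-hydroxy-2,4-bis(methoxymethoxy)-3-methylbenzaldehyde F1; the symmetry of 4 again allows one product.
- Luche reduction of 12 (NaBH4, CeCl3·7H2O, MeOH, 0 °C) gives 2-[5-bromo-2,4-bis(methoxymethoxy)phenyl]prop-2-en-1-ol F2.
- Mitsunobu etherification of F1 with F2 (PPh3, DIAD, THF) gives 6-({2-[5-bromo-2,4-bis(methoxymethoxy)phenyl]prop-2-en-1-yl}oxy)-2,4-bis(methoxymethoxy)-3-methylbenzaldehyde F3.
- Wittig methylenation (Ph3P=CH2, THF) gives 1-bromo-5-{3-[2-ethenyl-3,5-bis(methoxymethoxy)-4-methylphenoxy]prop-1-en-2-yl}-2,4-bis(methoxymethoxy)benzene F4.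
- Ring-closing metathesis of F4 with the second-generation Grubbs catalyst in toluene at 80 °C forms C3=C4 and gives 15.

**Step 8.** The bulky borane may add slowly or with poor facial selectivity to an alkene flanked by the C5 acetal and the ortho acetal of ring B, or with the opposite sense to that assumed. The fallback sets out from 15 and returns at 21.
- Hydroboration with BH3·SMe2 and alkaline peroxide gives racemic trans alcohol, that is 17 together with its (3S,4R)-enantiomer F5.
- Dess–Martin oxidation gives racemic 3-[5-bromo-2,4-bis(methoxymethoxy)phenyl]-5,7-bis(methoxymethoxy)-6-methyl-2,3-dihydro-4H-chromen-4-one F6.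
- Asymmetric transfer hydrogenation with dynamic kinetic resolution (RuCl(p-cymene)[(R,R)-TsDPEN], HCO2H/Et3N) is expected to give the cis alcohol (3R,4R)-3-[5-bromo-2,4-bis(methoxymethoxy)phenyl]-5,7-bis(methoxymethoxy)-6-methyl-3,4-dihydro-2H-chromen-4-ol F7. The base epimerises C3 of F6 while the catalyst reduces one enantiomer. The catalyst configuration is chosen by analogy with aryl alkyl ketones.
- Geranylation under the conditions of step 9 gives (3R,4R)-3-{5-[(2E)-3,7-dimethylocta-2,6-dien-1-yl]-2,4-bis(methoxymethoxy)phenyl}-5,7-bis(methoxymethoxy)-6-methyl-3,4-dihydro-2H-chromen-4-ol F8.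
- Oxidation under the conditions of step 10 removes the C4 centre and gives 21.

**Step 9.** The aryllithium may be protonated before it is captured, the arylcopper may attack the substituted allylic terminus to give the branched isomer, or the alkoxide may be O-alkylated. The fallback reverses the polarity of the coupling, sets out from 17 and returns at 20.
- Miyaura borylation (PdCl2(dppf), B2pin2, KOAc, 1,4-dioxane, 80 °C) gives (3R,4S)-3-[2,4-bis(methoxymethoxy)-5-(4,4,5,5-tetramethyl-1,3,2-dioxaborolan-2-yl)phenyl]-5,7-bis(methoxymethoxy)-6-methyl-3,4-dihydro-2H-chromen-4-ol F9.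
- Suzuki–Miyaura-type coupling of F9 with 18 (Pd(PPh3)4, K2CO3, THF/H2O) gives 20. Reductive elimination from the allylpalladium intermediate at its less hindered terminus should give the linear E product.

**Step 11.** Acid-catalysed enolisation at C3 may erode the enantiomeric purity, and the C4′ hydroxyl may cyclise onto the neighbouring geranyl alkene once it is freed. Substitution of the electron-rich ring A by released methoxymethyl cation is a lesser concern. The fallback gives up preserving C3 in this step and separates instead; it sets out from 21 and returns at 22. Deprotection is run under the mildest conditions that keep the chain intact, whatever happens at C3, to give 22 mixed with its enantiomer (3S)-3-{5-[(2E)-3,7-dimethylocta-2,6-dien-1-yl]-2,4-dihydroxyphenyl}-5,7-dihydroxy-6-methyl-2,3-dihydro-4H-chromen-4-one F10. The two are then separated by preparative chromatography on a polysaccharide carbamate chiral stationary phase.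

## Further compounds

F1 | step 7 | 6-hydroxy-2,4-bis(methoxymethoxy)-3-methylbenzaldehyde | Cc1c(OCOC)cc(O)c(C=O)c1OCOC
F2 | step 7 | 2-[5-bromo-2,4-bis(methoxymethoxy)phenyl]prop-2-en-1-ol | C=C(CO)c1cc(Br)c(OCOC)cc1OCOC
F3 | step 7 | 6-({2-[5-bromo-2,4-bis(methoxymethoxy)phenyl]prop-2-en-1-yl}oxy)-2,4-bis(methoxymethoxy)-3-methylbenzaldehyde | C=C(COc1cc(OCOC)c(C)c(OCOC)c1C=O)c1cc(Br)c(OCOC)cc1OCOC
F4 | step 7 | 1-bromo-5-{3-[2-ethenyl-3,5-bis(methoxymethoxy)-4-methylphenoxy]prop-1-en-2-yl}-2,4-bis(methoxymethoxy)benzene | C=Cc1c(OCC(=C)c2cc(Br)c(OCOC)cc2OCOC)cc(OCOC)c(C)c1OCOC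
F5 | step 8 | (3S,4R)-3-[5-bromo-2,4-bis(methoxymethoxy)phenyl]-5,7-bis(methoxymethoxy)-6-methyl-3,4-dihydro-2H-chromen-4-ol (enantiomer of 17, formed with it as the racemate) | COCOc1cc(OCOC)c(Br)cc1[C@H]1COc2cc(OCOC)c(C)c(OCOC)c2[C@@H]1O
F6 | step 8 | 3-[5-bromo-2,4-bis(methoxymethoxy)phenyl]-5,7-bis(methoxymethoxy)-6-methyl-2,3-dihydro-4H-chromen-4-one (racemic) | COCOc1cc(OCOC)c(Br)cc1C1COc2cc(OCOC)c(C)c(OCOC)c2C1=O
F7 | step 8 | (3R,4R)-3-[5-bromo-2,4-bis(methoxymethoxy)phenyl]-5,7-bis(methoxymethoxy)-6-methyl-3,4-dihydro-2H-chromen-4-ol (cis) | COCOc1cc(OCOC)c(Br)cc1[C@@H]1COc2cc(OCOC)c(C)c(OCOC)c2[C@@H]1O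
F8 | step 8 | (3R,4R)-3-{5-[(2E)-3,7-dimethylocta-2,6-dien-1-yl]-2,4-bis(methoxymethoxy)phenyl}-5,7-bis(methoxymethoxy)-6-methyl-3,4-dihydro-2H-chromen-4-ol (cis) | CC(C)=CCC/C(C)=C/Cc1cc([C@@H]2COc3cc(OCOC)c(C)c(OCOC)c3[C@@H]2O)c(OCOC)cc1OCOC
F9 | step 9 | (3R,4S)-3-[2,4-bis(methoxymethoxy)-5-(4,4,5,5-tetramethyl-1,3,2-dioxaborolan-2-yl)phenyl]-5,7-bis(methoxymethoxy)-6-methyl-3,4-dihydro-2H-chromen-4-ol | COCOc1cc(OCOC)c(B2OC(C)(C)C(C)(C)O2)cc1[C@@H]1COc2cc(OCOC)c(C)c(OCOC)c2[C@H]1O
F10 | step 11 | (3S)-3-{5-[(2E)-3,7-dimethylocta-2,6-dien-1-yl]-2,4-dihydroxyphenyl}-5,7-dihydroxy-6-methyl-2,3-dihydro-4H-chromen-4-one | CC(C)=CCC/C(C)=C/Cc1cc([C@H]2COc3cc(O)c(C)c(O)c3C2=O)c(O)cc1O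
A1 | alternative 1 | methyl 8-{5-[(2E)-3,7-dimethylocta-2,6-dien-1-yl]-2,4-bis(methoxymethoxy)phenyl}-9-hydroxy-2-methyl-3,5,7-trioxononanoate (stereocentres undefined) | CC(C)=CCC/C(C)=C/Cc1cc(C(CO)C(=O)CC(=O)CC(=O)C(C)C(=O)OC)c(OCOC)cc1OCOC
A2 | alternative 1 | 3-{5-[(2E)-3,7-dimethylocta-2,6-dien-1-yl]-2,4-bis(methoxymethoxy)phenyl}-5,7-dihydroxy-6-methyl-2,3-dihydro-4H-chromen-4-one (racemic) | CC(C)=CCC/C(C)=C/Cc1cc(C2COc3cc(O)c(C)c(O)c3C2=O)c(OCOC)cc1OCOC
A3 | alternative 2 | 1-[2,4-bis(tert-butyldimethylsilyloxy)-6-methoxy-3-methylphenyl]-2-{2,4-bis(tert-butyldimethylsilyloxy)-5-[(2E)-3,7-dimethylocta-2,6-dien-1-yl]phenyl}-2-diazoethan-1-one | CC(C)=CCC/C(C)=C/Cc1cc(C(=[N+]=[N-])C(=O)c2c(OC)cc(O[Si](C)(C)C(C)(C)C)c(C)c2O[Si](C)(C)C(C)(C)C)c(O[Si](C)(C)C(C)(C)C)cc1O[Si](C)(C)C(C)(C)C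
A4 | alternative 2 | (3R)-5,7-bis(tert-butyldimethylsilyloxy)-3-{2,4-bis(tert-butyldimethylsilyloxy)-5-[(2E)-3,7-dimethylocta-2,6-dien-1-yl]phenyl}-6-methyl-2,3-dihydro-4H-chromen-4-one | CC(C)=CCC/C(C)=C/Cc1cc([C@@H]2COc3cc(O[Si](C)(C)C(C)(C)C)c(C)c(O[Si](C)(C)C(C)(C)C)c3C2=O)c(O[Si](C)(C)C(C)(C)C)cc1O[Si](C)(C)C(C)(C)C
A5 | alternative 3 | (1S,2R)-1-[6-bromo-2,4-bis(methoxymethoxy)-3-methylphenyl]-2-{5-[(2E)-3,7-dimethylocta-2,6-dien-1-yl]-2,4-bis(methoxymethoxy)phenyl}propane-1,3-diol | CC(C)=CCC/C(C)=C/Cc1cc([C@H](CO)[C@H](O)c2c(Br)cc(OCOC)c(C)c2OCOC)c(OCOC)cc1OCOC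
A6 | alternative 3 | (3R,4S)-3-{5-[(2E)-3,7-dimethylocta-2,6-dien-1-yl]-2,4-bis(methoxymethoxy)phenyl}-5,7-bis(methoxymethoxy)-6-methyl-3,4-dihydro-2H-chromen-4-ol (identical with 20) | CC(C)=CCC/C(C)=C/Cc1cc([C@@H]2COc3cc(OCOC)c(C)c(OCOC)c3[C@H]2O)c(OCOC)cc1OCOC
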